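In per cent of the Q charged, the runs nearly coincide: at 6.00 h Q stands at 51.9%, 52.0% and 52.1% in oak, ash and cedar, so across these charges I reckon Q as first-order, with 0.109 h⁻¹, which leaves 41.7% at 8.0 h.

| flask | Q | D | J | remark | time |
|---|---|---|---|---|---|
| oak | 10 mM | 20 mM | 15 mM | run made earlier |  |
| ash | 10 mM | 20 mM | 24 mM | run made earlier |  |
| cedar | 5 mM | 20 mM | 11 mM | run made earlier |  |
| flask | 10 mM | 20.0 mM | 11.0 mM |  | 8.0 h |

| run | time / h | X / % | Z / % | Q / % |
|---|---|---|---|---|
| oak | 0.500 | 1.3 | 3.9 | 94.7 |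
| oak | 0.833 | 1.6 | 6.3 | 91.3 |
| oak | 1.33 | 2.6 | 10.8 | 86.3 |
| oak | 2.00 | 3.6 | 15.9 | 80.3 |
| oak | 3.00 | 4.5 | 23.2 | 72.4 |
| oak | 4.00 | 5.0 | 29.7 | 65.0 |
| oak | 6.00 | 7.2 | 40.6 | 51.9 |
| ash | 0.500 | 1.4 | 3.7 | 94.9 |
| ash | 0.833 | 1.9 | 6.5 | 91.7 |
| ash | 1.33 | 3.0 | 10.5 | 86.8 |
| ash | 2.00 | 3.3 | 15.8 | 81.1 |
| ash | 3.00 | 4.6 | 22.8 | 72.2 |
| ash | 4.00 | 5.4 | 29.4 | 65.0 |
| ash | 6.00 | 6.7 | 40.7 | 52.0 |
| cedar | 0.500 | 1.7 | 3.7 | 94.4 |
| cedar | 1.50 | 2.7 | 12.0 | 85.0 |
| cedar | 3.00 | 4.4 | 23.1 | 72.2 |
| cedar | 5.00 | 6.4 | 35.5 | 58.0 |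
| cedar | 6.00 | 6.6 | 41.2 | 52.1 |

(standard deviation of a reading: 0.3 percentage points)

* ratio of X to Z at 12 min
* ratio of X to Z at 80 min
* ratio of X to Z at 8.0 h
* which of X and Z there is more of at 8.0 h

- as a solid, counted per litre of solution: J
- what was read earlier has a scatter of 0.3 percentage points, one standard deviation
- at the start none of J is in solution

I take the fast step as settled: a short-lived intermediate, in steady state, forms at Q's pace and is shared at once between D and dissolved J, so X per Z should follow [D]/[dissolved J]. The split, X gained per Z gained between 2.00 h and 6.00 h in oak and ash together (a selectivity factor), reads 0.141. Those two runs read 0.263 at 80 min, and I carry that over; 12 min lies before any reading, so I give it no number. From their mean 6.00 h values, X 6.95% and Z 40.6%, I share out the further 10.2% of Q by the split, which gives 0.166 at 8.0 h.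

The weak link is the constant split. If each Z takes one J, free J is charge minus Z. By that count cedar reached 8.94 mM with no visible change in its readings, but by my reckoning this flask reaches 6.04 mM at 8.0 h. Taking that cedar value as the highest possible solubility and the mean free J of the last stretch, 6.49 mM, the split there becomes 0.194, and I commit to 0.175, with Z ahead.

The forecast says 0.75, 0.24 and 0.165, with Z ahead, a little below mine at the later times, and calls the first “a poorly constrained extrapolation”.

The flask gives 0.696, 0.246 and 0.171, with X at 8.44% and Z at 49.4%.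

    D + L → X (k = 22.9 M⁻¹ min⁻¹)
    J ⇌ G, rate k2*(cs2 - [G]) while solid is left; crystals form when [G] > cs2 (solubility = 8.00 mM, k = 0.0428 min⁻¹)
    G + L → Z (k = 406 M⁻¹ min⁻¹)
    Q → L (k = 0.00180 min⁻¹)

Now take the neighbouring flask, the same as this one but with 6.6 mM of J. With G's ceiling at 8.0 mM and [D] held near its charge, X gained per Z gained, once the solid has dissolved, is the split times that ceiling over [G], and [G] is then the free J. In this neighbour free J falls from 5.02 mM at 2.00 h, if all has dissolved by then, to 2.13 mM at 8.0 h. Summing over that fall, starting from the mean X of oak and ash at 2.00 h, 3.45%, I reach 13.1%. At 8.00 h this neighbour holds G at 2.13 mM, X at 13.1% and a ratio of 0.294.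

Readings and results are simulated for substances that don't exist; noise was put on by code.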